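## Retrosynthetic overview
- Last step: remove the TIPS group from the guaiacyl phenol.
- The dihydrobenzofuran is the only ring formed, and it is formed last. It comes from dehydrogenative dearomatisation of the symmetric syringyl ring (DDQ) and 5-exo capture by the ortho-phenol of the vanillin-derived ring. C3 of the 1,2-diarylpropan-1-ol precursor fixes C2 as trans.
- C3 is set by Ir-catalysed asymmetric hydrogenation of a trisubstituted 2,3-diarylallyl alcohol. That alcohol comes from Cacchi-type hydroarylation of an aryl alkyne with 5-iodovanillin acetate.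
- The alkyne comes from Sonogashira coupling of an iodosyringyl ether carrying the erythro β-O-4 unit. That unit is made from acetovanillone and 4-iodosyringol (from syringol): α-bromination, Williamson etherification, hydroxymethylation, then Ru-catalysed asymmetric transfer hydrogenation with dynamic kinetic resolution.

Assumptions:
- The target is the 2,3-trans dihydrobenzofuran (2R,3S) with an erythro (αS,βR) glycerol unit. I checked both against the SMILES.
- Reagents are numbered only where they supply carbon skeleton.

## Route

**Step 1**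
Reactants: 1 syringol (2,6-dimethoxyphenol)
Product: 2 4-iodo-2,6-dimethoxyphenol
Conditions: NIS, MeCN, 0 °C → rt
Reagents that add atoms: N-iodosuccinimide, O=C1CCC(=O)N1I
Why: Electrophilic iodination of the symmetric phenol goes only para to OH, because both ortho positions are blocked by OMe.

**Step 2**
Reactants: 3 acetovanillone
Product: 4 1-[3-methoxy-4-(triisopropylsilyloxy)phenyl]ethan-1-one
Conditions: TIPSCl, imidazole, DMF, rt
Reagents that add atoms: TIPSCl, CC(C)[Si](Cl)(C(C)C)C(C)C
Why: Phenol silylation. TIPS survives the bases used later and is removed at the end without touching the aldehyde.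

**Step 3**
Reactants: 4
Product: 5 2-bromo-1-[3-methoxy-4-(TIPSO)phenyl]ethan-1-one
Conditions: CuBr2, EtOAc/CHCl3 1:1, reflux
Reagents that add atoms: CuBr2, Br[Cu]Br
Why: CuBr2 brominates the ketone α-position selectively without brominating the electron-rich ring.

**Step 4**
Reactants: 5 and 2
Product: 6 2-(4-iodo-2,6-dimethoxyphenoxy)-1-[3-methoxy-4-(TIPSO)phenyl]ethan-1-one
Conditions: K2CO3, acetone, 50 °C
Reagents that add atoms: none
Why: Williamson SN2 of the syringyl phenoxide on the phenacyl bromide forms the aryl ether; this is the standard entry to β-O-4 units.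

**Step 5**
Reactants: 6
Product: 7 3-hydroxy-2-(4-iodo-2,6-dimethoxyphenoxy)-1-[3-methoxy-4-(TIPSO)phenyl]propan-1-one (racemic at C2)
Conditions: 37% aq. HCHO (1.3 equiv), K2CO3 (0.2 equiv), THF, 0 °C → rt
Reagents that add atoms: formaldehyde, C=O
Why: Base-mediated aldol-type hydroxymethylation at the doubly activated α-CH2. Limiting HCHO avoids bis-hydroxymethylation.

**Step 6**
Reactants: 7
Product: 8 (1S,2R)-2-(4-iodo-2,6-dimethoxyphenoxy)-1-[3-methoxy-4-(TIPSO)phenyl]propane-1,3-diol (erythro)
Conditions: RuCl[(R,R)-TsDPEN](p-cymene) (2 mol %), HCO2H/Et3N 5:2, CH2Cl2, 35 °C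
Reagents that add atoms: none (formate supplies only H)
Why: Noyori–Ikariya asymmetric transfer hydrogenation with dynamic kinetic resolution, since Et3N epimerises the acidic α-CH(OAr). The (R,R) catalyst is expected to give αS by the usual facial rule, with the CIP descriptor flipping because the side chain outranks the aryl group.
Proposed new method: DKR–ATH of an α-aryloxy-β-hydroxy aryl ketone. The mechanistic reasoning is that the Ru–H delivers hydride anti to the OAr group in the favoured CH/π-stabilised transition state, which gives erythro. The closest known reactions are DKR–ATH of α-alkoxy/aryloxy β-keto esters and of α-substituted aryl ketones.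

**Step 7**
Reactants: 8 and 9 propargyl alcohol
Product: 10 (1S,2R)-2-[4-(3-hydroxyprop-1-yn-1-yl)-2,6-dimethoxyphenoxy]-1-[3-methoxy-4-(TIPSO)phenyl]propane-1,3-diol
Conditions: PdCl2(PPh3)2 (3 mol %), CuI (5 mol %), Et3N, THF, rt
Reagents that add atoms: propargyl alcohol, C#CCO
Why: Sonogashira coupling of the aryl iodide. The free hydroxyl groups and the stereocentres are untouched, since there is no carbonyl α to any stereocentre.

**Step 8**
Reactants: 11 5-iodovanillin (4-hydroxy-3-iodo-5-methoxybenzaldehyde)
Product: 12 4-formyl-2-iodo-6-methoxyphenyl acetate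
Conditions: Ac2O, pyridine, cat. DMAP, CH2Cl2, 0 °C
Reagents that add atoms: acetic anhydride, CC(=O)OC(C)=O
Why: Capping the o-iodophenol prevents Larock benzofuran formation in the next step.

**Step 9**
Reactants: 10 and 12
Product: 13, the (Z)-2,3-diarylallyl alcohol: aryl acetate of 2-(2-acetoxy-3-methoxy-5-formylphenyl)-3-[4-(glycerol ether)-3,5-dimethoxyphenyl]prop-2-en-1-ol
Conditions: Pd(OAc)2 (5 mol %), PPh3 (10 mol %), HCO2H (3 equiv), Et3N (5 equiv), DMF, 60 °C
Reagents that add atoms: none (formate gives H; the aryl comes from reactant 12)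
Why: Cacchi-type reductive hydroarylation. Syn-carbopalladation puts the aryl group on the CH2OH-bearing alkyne carbon and Pd on the syringyl-bearing carbon, then formate delivers H. The aldehyde and the glycerol stereocentres are untouched.

**Step 10**
Reactants: 13
Product: 14, the (S)-2-aryl-3-syringylpropan-1-ol bearing the (1S,2R)-glycerol ether (acetate still on)
Conditions: [Ir(cod)(P,N)]BArF (1 mol %), H2 (50 bar), CH2Cl2, rt; the ligand enantiomer is chosen to give (S)
Reagents that add atoms: none (H2)
Why: Asymmetric hydrogenation of a trisubstituted allylic alcohol with an Ir–P,N catalyst. The hydroxyl group directs the catalyst, and this sets C3 (future C3, S).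

**Step 11**
Reactants: 14
Product: 15, the same compound with the free ring-C phenol
Conditions: K2CO3, MeOH, 0 °C, 30 min
Reagents that add atoms: none
Why: Mild methanolysis of the aryl acetate. TIPS and the aldehyde survive, and no stereocentre is acidic.

**Step 12 (key step)**
Reactants: 15
Product: 16, the target carrying a TIPS ether on the guaiacyl phenol
Conditions: DDQ (1.1 equiv), anhydrous CH2Cl2, 4 Å MS, 0 °C → rt
Reagents that add atoms: none (DDQ leaves as DDQH2)
Why: DDQ removes hydride from the benzylic CH2 of the electron-rich symmetric syringyl ring. This gives a quinoid (aromaticity-broken) p-alkoxybenzyl cation, whose two faces are differentiated by the adjacent C3 centre. The ortho-phenol then closes 5-exo onto it. The closure is reversible under the acidic DDQH2 medium and is expected to favour trans by sterics, giving (2R,3S).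
Proposed new method: DDQ dehydrogenative oxa-cyclisation of a 1,2-diarylpropan-1-ol with a free phenol. The closest known reactions are DDQ cyclisations to 2-aryl-dihydrobenzofurans and PMB-type DDQ oxidation. Selectivity over the guaiacyl α-OH rests on the syringyl ring being more electron-rich and the closure being intramolecular.

**Step 13**
Reactants: 16
Product: 17, the target
Conditions: TBAF (1.2 equiv), AcOH (1.2 equiv), THF, 0 °C
Reagents that add atoms: none (H comes from AcOH)
Why: Buffered fluoride cleaves the aryl silyl ether. The buffer avoids base-mediated damage to the aldehyde and the β-aryloxy α-alcohol.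

## Compound list
1 | syringol | COc1cccc(OC)c1O | starting material
2 | 4-iodo-2,6-dimethoxyphenol | COc1cc(I)cc(OC)c1O | intermediate
3 | acetovanillone | CC(=O)c1ccc(O)c(OC)c1 | starting material
4 | 4′-TIPSO-3′-methoxyacetophenone | CC(=O)c1ccc(O[Si](C(C)C)(C(C)C)C(C)C)c(OC)c1 | intermediate
5 | α-bromoketone | BrCC(=O)c1ccc(O[Si](C(C)C)(C(C)C)C(C)C)c(OC)c1 | intermediate
6 | aryloxy ketone | COc1cc(C(=O)COc2c(OC)cc(I)cc2OC)ccc1O[Si](C(C)C)(C(C)C)C(C)C | intermediate
7 | β-hydroxy-α-aryloxy ketone (racemic) | COc1cc(C(=O)C(CO)Oc2c(OC)cc(I)cc2OC)ccc1O[Si](C(C)C)(C(C)C)C(C)C | intermediate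
8 | (1S,2R)-erythro diol | COc1cc([C@H](O)[C@@H](CO)Oc2c(OC)cc(I)cc2OC)ccc1O[Si](C(C)C)(C(C)C)C(C)C | intermediate
9 | propargyl alcohol | C#CCO | starting material
10 | alkyne | COc1cc([C@H](O)[C@@H](CO)Oc2c(OC)cc(C#CCO)cc2OC)ccc1O[Si](C(C)C)(C(C)C)C(C)C | intermediate
11 | 5-iodovanillin | COc1cc(C=O)cc(I)c1O | starting material
12 | 4-formyl-2-iodo-6-methoxyphenyl acetate | COc1cc(C=O)cc(I)c1OC(C)=O | intermediate
13 | (Z)-2,3-diarylallyl alcohol | COc1cc([C@H](O)[C@@H](CO)Oc2c(OC)cc(/C=C(\CO)c3cc(C=O)cc(OC)c3OC(C)=O)cc2OC)ccc1O[Si](C(C)C)(C(C)C)C(C)C | intermediate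
14 | (S)-hydrogenated acetate | COc1cc([C@H](O)[C@@H](CO)Oc2c(OC)cc(C[C@H](CO)c3cc(C=O)cc(OC)c3OC(C)=O)cc2OC)ccc1O[Si](C(C)C)(C(C)C)C(C)C | intermediate
15 | free phenol | COc1cc([C@H](O)[C@@H](CO)Oc2c(OC)cc(C[C@H](CO)c3cc(C=O)cc(OC)c3O)cc2OC)ccc1O[Si](C(C)C)(C(C)C)C(C)C | intermediate
16 | TIPS-protected target | COc1cc([C@H](O)[C@@H](CO)Oc2c(OC)cc([C@@H]3Oc4c(OC)cc(C=O)cc4[C@H]3CO)cc2OC)ccc1O[Si](C(C)C)(C(C)C)C(C)C | intermediate
17 | target (CID53356209) | COc1cc([C@H](O)[C@@H](CO)Oc2c(OC)cc([C@@H]3Oc4c(OC)cc(C=O)cc4[C@H]3CO)cc2OC)ccc1O | target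

## Totals
- Total steps: 13.
- Longest linear sequence: 11 (acetovanillone → 4 → 5 → 6 → 7 → 8 → 10 → 13 → 14 → 15 → 16 → 17). Steps 1 and 8 run in parallel.

## Three steps most likely to fail
1. **Step 6 (DKR–ATH).** Diastereoselectivity (erythro vs threo) and ee are unproven on this substrate.
   - Fallback: reduce racemic 7 with Zn(BH4)2, which is expected to give erythro by chelation control, then resolve the enantiomers by preparative chiral HPLC or lipase acylation.
2. **Step 10 (Ir hydrogenation).** The free hydroxyls or the aldehyde may poison the catalyst or be reduced, and the ee may be low.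
   - Fallback: hydrogenate non-selectively, for example with diimide. The two C3 epimers are diastereomers because the glycerol centres are already fixed, so separate them by HPLC.
3. **Step 12 (DDQ cyclisation).** Problems could be competing oxidation of the guaiacyl α-OH, loss of C3 stereochemistry through elimination to the stilbene, or a poor trans:cis ratio.
   - Fallback: skip steps 10–12. Deacetylate 13 and cyclise it directly by confined chiral Brønsted-acid (IDPi) hydroalkoxylation. This sets C3 by enantioselective protonation of the same quinoid cation.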